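**Strategy.** The lower flavan-3,4-diol is traced back to a flat flavonol ether whose pyranone ring C is made by a [3+3] annulation. On lower ring A, C4a (bearing C4) and the ether carbon C8a are adjacent, so a 2-fluorobenzoyl chloride (C4 acyl, C8a–F) is a 1,3-dielectrophile and the lithium enolate of an α-benzyloxy aryl ketone (C3, C2, O1) a 1,3-dinucleophile: C-acylation makes C3–C4 and enolate-oxygen SNAr makes O1–C8a in one pot. The all-cis C2/C3/C4 triad follows by conjugate reduction and dynamic kinetic transfer hydrogenation; the upper 2,4-trans flavan is grown on C6 by rhodium-catalysed arylation, transfer hydrogenation and Mitsunobu closure.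

Key step: step 7

Remark: 1, 7 and 8 are taken as catalogue compounds; the upper C4 is R in 17–21 and S in 22 for the same spatial arrangement, because the CIP priorities change on debenzylation.

Step 1
Reactants: 1 2-fluoro-3,4-dihydroxybenzaldehyde
Product: 2 3-(benzyloxy)-2-fluoro-4-hydroxybenzaldehyde
Conditions: NaH (2.2 equiv), DMSO, rt; BnBr (1.0 equiv); then aq. HCl
Reagents that add atoms: benzyl bromide, BrCc1ccccc1
Why: Williamson etherification of the dianion, in which the 3-oxide, not delocalised onto the para-formyl group, is the more nucleophilic oxygen and should be benzylated first.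

Step 2
Reactants: 2 3-(benzyloxy)-2-fluoro-4-hydroxybenzaldehyde
Product: 3 3-(benzyloxy)-5-bromo-2-fluoro-4-hydroxybenzaldehyde
Conditions: Br2, NaOAc, AcOH, rt
Reagents that add atoms: bromine, BrBr
Why: Electrophilic aromatic bromination goes ortho to the free 4-hydroxyl (para position blocked by the formyl group), as in the bromination of vanillin.

Step 3
Reactants: 3 3-(benzyloxy)-5-bromo-2-fluoro-4-hydroxybenzaldehyde
Product: 4 3,4-bis(benzyloxy)-5-bromo-2-fluorobenzaldehyde
Conditions: BnBr, K2CO3, DMF, 50 °C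
Reagents that add atoms: benzyl bromide, BrCc1ccccc1
Why: Williamson etherification of the remaining phenol.

Step 4
Reactants: 4 3,4-bis(benzyloxy)-5-bromo-2-fluorobenzaldehyde
Product: 5 3,4-bis(benzyloxy)-5-bromo-2-fluorobenzoic acid
Conditions: NaClO2, NaH2PO4, 2-methyl-2-butene, t-BuOH/H2O, rt
Reagents that add atoms: sodium chlorite, [Na+].[O-]Cl=O
Why: Pinnick oxidation converts the aldehyde to the acid, with the alkene scavenging hypochlorite so that the electron-rich rings are not chlorinated.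

Step 5
Reactants: 5 3,4-bis(benzyloxy)-5-bromo-2-fluorobenzoic acid
Product: 6 3,4-bis(benzyloxy)-5-bromo-2-fluorobenzoyl chloride
Conditions: (COCl)2, DMF (cat.), CH2Cl2, 0 °C to rt
Reagents that add atoms: oxalyl chloride, ClC(=O)C(=O)Cl
Why: Acid chloride formation through the Vilsmeier-type chloroiminium activation, which leaves aryl bromide, fluoride and benzyl ethers untouched.

Step 6
Reactants: 7 2-(benzyloxy)-N-methoxy-N-methylacetamide; 8 [4-(benzyloxy)phenyl]magnesium bromide
Product: 9 2-(benzyloxy)-1-[4-(benzyloxy)phenyl]ethan-1-one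
Conditions: THF, 0 °C; then 1 M HCl
Reagents that add atoms: none
Why: Weinreb ketone synthesis, in which the chelated tetrahedral intermediate prevents over-addition.

Step 7
Reactants: 6 3,4-bis(benzyloxy)-5-bromo-2-fluorobenzoyl chloride; 9 2-(benzyloxy)-1-[4-(benzyloxy)phenyl]ethan-1-one
Product: 11 3,7,8-tris(benzyloxy)-2-[4-(benzyloxy)phenyl]-6-bromo-4H-chromen-4-one, via 2-benzyloxy-1,3-diketone 10 (not isolated)
Conditions: 9 (2.2 equiv), LiN(SiMe3)2 (2.3 equiv), THF, −78 °C; add 6, −78 to 0 °C; then DMF, 80 °C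
Reagents that add atoms: none
Why: The lithium enolate of 9 is C-acylated by 6 (crossed Claisen-type acylation, any O-acyl enol ester being funnelled to the diketonate by acyl transfer to the excess enolate), which makes C3–C4 and gives the lithium diketonate of 10; on warming in DMF its enolate oxygen on the C2 side attacks C8a, ortho to the new C4 carbonyl, and fluoride leaves (intramolecular SNAr by addition–elimination), which makes O1–C8a. The closest known reaction type is the chromone, flavone and 4-quinolone synthesis from 2-halobenzoyl chlorides and enolates (C-acylation, then cyclising SNAr). The only ring closed is pyranone ring C, a six-membered closure of the 6-endo-trig kind at the C4a=C8a bond, whose Meisenheimer charge is taken up by the C4 carbonyl. No stereocenter is formed: C2 and C3 stay sp2 and C4 is a carbonyl, so the three stereocenters of ring C are left to steps 14 and 15. The step needs C- over O-acylation, a single mode of ring closure and an untouched C6–Br: the lithium counter-ion at low temperature and the stability of the diketonate secure the first, only O1 can reach C8a through a six-membered transition state and fluorine is the only leaving group activated by the ortho carbonyl, and bromine, meta to that carbonyl, is not activated.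

Step 8
Reactants: 11 3,7,8-tris(benzyloxy)-2-[4-(benzyloxy)phenyl]-6-bromo-4H-chromen-4-one
Product: 12 3,7,8-tris(benzyloxy)-2-[4-(benzyloxy)phenyl]-6-(4,4,5,5-tetramethyl-1,3,2-dioxaborolan-2-yl)-4H-chromen-4-one
Conditions: B2pin2, Pd(dppf)Cl2 (cat.), KOAc, dioxane, 90 °C
Reagents that add atoms: bis(pinacolato)diboron, CC1(C)OB(OC1(C)C)B1OC(C)(C)C(C)(C)O1
Why: Miyaura borylation of the aryl bromide, to which the flavone carbonyl and the benzyl ethers are inert.

Step 9
Reactants: 13 2,3,4-trihydroxybenzaldehyde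
Product: 14 3,4-bis(benzyloxy)-2-hydroxybenzaldehyde
Conditions: BnBr (2.1 equiv), K2CO3 (2.1 equiv), DMF, rt
Reagents that add atoms: benzyl bromide, BrCc1ccccc1
Why: Selective Williamson etherification, in which the 2-hydroxyl, hydrogen-bonded to the formyl group, is the least reactive and should stay free.

Step 10
Reactants: 14 3,4-bis(benzyloxy)-2-hydroxybenzaldehyde; 15 1-[4-(benzyloxy)phenyl]ethan-1-one
Product: 16 (E)-3-[3,4-bis(benzyloxy)-2-hydroxyphenyl]-1-[4-(benzyloxy)phenyl]prop-2-en-1-one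
Conditions: KOH, EtOH/H2O, rt; then AcOH
Reagents that add atoms: none
Why: Claisen–Schmidt condensation gives the thermodynamic (E)-enone, and the mild acetic acid work-up avoids cyclisation to a flavylium salt.

Step 11
Reactants: 12 flavone 6-boronate; 16 (E)-2-hydroxychalcone
Product: 17 (3R)-3-[3,4-bis(benzyloxy)-2-hydroxyphenyl]-1-[4-(benzyloxy)phenyl]-3-{3,7,8-tris(benzyloxy)-2-[4-(benzyloxy)phenyl]-4-oxo-4H-chromen-6-yl}propan-1-one
Conditions: [Rh(OH)((R)-BINAP)]2 (cat.), KOH (aq., substoichiometric), dioxane/H2O, 50 °C; 16 in excess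
Reagents that add atoms: none
Why: Hayashi–Miyaura asymmetric 1,4-addition: the aryl–rhodium species inserts the (E)-enone, and the (R)-BINAP ligand is expected, from the facial model for acyclic (E)-enones, to set the diarylmethine carbon (the future upper C4) as 3R; the tetrasubstituted flavone enone does not compete.

Step 12
Reactants: 17 (3R)-β,β-diaryl ketone
Product: 18 (1R,3R)-3-[3,4-bis(benzyloxy)-2-hydroxyphenyl]-1-[4-(benzyloxy)phenyl]-3-{3,7,8-tris(benzyloxy)-2-[4-(benzyloxy)phenyl]-4-oxo-4H-chromen-6-yl}propan-1-ol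
Conditions: RuCl[(R,R)-TsDPEN](p-cymene) (cat.), HCO2H/Et3N (5:2), DMF, rt
Reagents that add atoms: none
Why: Noyori–Ikariya asymmetric transfer hydrogenation of the aryl ketone, in which the (R,R) catalyst should give the 1R carbinol under catalyst control and leave the vinylogous-ester carbonyl of the flavone alone.

Step 13
Reactants: 18 (1R,3R)-phenol-alcohol
Product: 19 3,7,8-tris(benzyloxy)-2-[4-(benzyloxy)phenyl]-6-{(2S,4R)-7,8-bis(benzyloxy)-2-[4-(benzyloxy)phenyl]chroman-4-yl}-4H-chromen-4-one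
Conditions: PPh3, DIAD, THF, 0 °C to rt
Reagents that add atoms: none
Why: Intramolecular Mitsunobu etherification: the phenol displaces the activated benzylic hydroxyl with inversion (1R carbinol to 2S), which closes the upper pyran ring with the 2,4-trans relationship.

Step 14
Reactants: 19 flavan–flavone
Product: 20 3,7,8-tris(benzyloxy)-2-[4-(benzyloxy)phenyl]-6-{(2S,4R)-7,8-bis(benzyloxy)-2-[4-(benzyloxy)phenyl]chroman-4-yl}chroman-4-one, mixture of stereoisomers at C2 and C3 of the lower unit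
Conditions: LiBH(s-Bu)3, THF, −78 °C; then AcOH, −78 °C
Reagents that add atoms: none
Why: Conjugate (1,4) hydride reduction of the chromone by the hindered borohydride followed by protonation of the lithium enolate; no lasting stereocenter is set, as C2 and C3 are equilibrated in step 15.

Step 15
Reactants: 20 3-benzyloxyflavanone mixture
Product: 21 (2R,3R,4R)-3,7,8-tris(benzyloxy)-2-[4-(benzyloxy)phenyl]-6-{(2S,4R)-7,8-bis(benzyloxy)-2-[4-(benzyloxy)phenyl]chroman-4-yl}chroman-4-ol
Conditions: RuCl[(S,S)-TsDPEN](p-cymene) (cat.), HCO2H, Et3N, DBU, MeCN, 40 °C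
Reagents that add atoms: none
Why: Noyori–Ikariya asymmetric transfer hydrogenation with dynamic kinetic resolution: C3 epimerises by enolisation and C2 by base-mediated retro-oxa-Michael ring opening and re-closure, the (S,S) catalyst delivers hydride to the face that makes C4 R, and the fastest substrate should be the 2,3-cis ketone of the 2R series, whose axial C3 benzyloxy group lies anti to the incoming hydride (polar Felkin–Anh) and whose C2 aryl group is on the far side, so that C2, C3 and C4 end all-cis.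

Step 16
Reactants: 21 heptabenzyl ether
Product: 22 (2R,3R,4R)-6-[(2S,4S)-7,8-dihydroxy-2-(4-hydroxyphenyl)chroman-4-yl]-2-(4-hydroxyphenyl)chromane-3,4,7,8-tetrol (target)
Conditions: H2 (1 atm), Pd(OH)2/C, THF/H2O, rt
Reagents that add atoms: none
Why: Hydrogenolysis of the seven benzyl ethers under neutral, methanol-free conditions, which should spare the benzylic C4 hydroxyl and the benzylic ring ethers, as is usual for benzyl-protected proanthocyanidins.

**Compound list**

1 | 2-fluoro-3,4-dihydroxybenzaldehyde | O=Cc1ccc(O)c(O)c1F | starting material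
2 | 3-(benzyloxy)-2-fluoro-4-hydroxybenzaldehyde | O=Cc1ccc(O)c(OCc2ccccc2)c1F | intermediate
3 | 3-(benzyloxy)-5-bromo-2-fluoro-4-hydroxybenzaldehyde | O=Cc1cc(Br)c(O)c(OCc2ccccc2)c1F | intermediate
4 | 3,4-bis(benzyloxy)-5-bromo-2-fluorobenzaldehyde | O=Cc1cc(Br)c(OCc2ccccc2)c(OCc2ccccc2)c1F | intermediate
5 | 3,4-bis(benzyloxy)-5-bromo-2-fluorobenzoic acid | OC(=O)c1cc(Br)c(OCc2ccccc2)c(OCc2ccccc2)c1F | intermediate
6 | 3,4-bis(benzyloxy)-5-bromo-2-fluorobenzoyl chloride | ClC(=O)c1cc(Br)c(OCc2ccccc2)c(OCc2ccccc2)c1F | intermediate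
7 | 2-(benzyloxy)-N-methoxy-N-methylacetamide | CON(C)C(=O)COCc1ccccc1 | starting material
8 | [4-(benzyloxy)phenyl]magnesium bromide | Br[Mg]c1ccc(OCc2ccccc2)cc1 | starting material
9 | 2-(benzyloxy)-1-[4-(benzyloxy)phenyl]ethan-1-one | O=C(COCc1ccccc1)c1ccc(OCc2ccccc2)cc1 | intermediate
10 | 2-(benzyloxy)-1-[3,4-bis(benzyloxy)-5-bromo-2-fluorophenyl]-3-[4-(benzyloxy)phenyl]propane-1,3-dione (as its lithium enolate) | O=C(C(OCc1ccccc1)C(=O)c1cc(Br)c(OCc2ccccc2)c(OCc2ccccc2)c1F)c1ccc(OCc2ccccc2)cc1 | intermediate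
11 | 3,7,8-tris(benzyloxy)-2-[4-(benzyloxy)phenyl]-6-bromo-4H-chromen-4-one | O=c1c(OCc2ccccc2)c(-c2ccc(OCc3ccccc3)cc2)oc2c(OCc3ccccc3)c(OCc3ccccc3)c(Br)cc12 | intermediate
12 | 3,7,8-tris(benzyloxy)-2-[4-(benzyloxy)phenyl]-6-(4,4,5,5-tetramethyl-1,3,2-dioxaborolan-2-yl)-4H-chromen-4-one | O=c1c(OCc2ccccc2)c(-c2ccc(OCc3ccccc3)cc2)oc2c(OCc3ccccc3)c(OCc3ccccc3)c(B3OC(C)(C)C(C)(C)O3)cc12 | intermediate
13 | 2,3,4-trihydroxybenzaldehyde | O=Cc1ccc(O)c(O)c1O | starting material
14 | 3,4-bis(benzyloxy)-2-hydroxybenzaldehyde | O=Cc1ccc(OCc2ccccc2)c(OCc2ccccc2)c1O | intermediate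
15 | 1-[4-(benzyloxy)phenyl]ethan-1-one | CC(=O)c1ccc(OCc2ccccc2)cc1 | starting material
16 | (E)-3-[3,4-bis(benzyloxy)-2-hydroxyphenyl]-1-[4-(benzyloxy)phenyl]prop-2-en-1-one | O=C(/C=C/c1ccc(OCc2ccccc2)c(OCc2ccccc2)c1O)c1ccc(OCc2ccccc2)cc1 | intermediate
17 | (3R)-3-[3,4-bis(benzyloxy)-2-hydroxyphenyl]-1-[4-(benzyloxy)phenyl]-3-{3,7,8-tris(benzyloxy)-2-[4-(benzyloxy)phenyl]-4-oxo-4H-chromen-6-yl}propan-1-one | O(Cc9ccccc9)c1ccc(C(=O)C[C@@H](c5cc4c(c(OCc9ccccc9)c5OCc9ccccc9)oc(-c8ccc(OCc9ccccc9)cc8)c(OCc9ccccc9)c4=O)c3ccc(OCc9ccccc9)c(OCc9ccccc9)c3O)cc1 | intermediate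
18 | (1R,3R)-3-[3,4-bis(benzyloxy)-2-hydroxyphenyl]-1-[4-(benzyloxy)phenyl]-3-{3,7,8-tris(benzyloxy)-2-[4-(benzyloxy)phenyl]-4-oxo-4H-chromen-6-yl}propan-1-ol | O(Cc9ccccc9)c1ccc([C@H](O)C[C@@H](c5cc4c(c(OCc9ccccc9)c5OCc9ccccc9)oc(-c8ccc(OCc9ccccc9)cc8)c(OCc9ccccc9)c4=O)c3ccc(OCc9ccccc9)c(OCc9ccccc9)c3O)cc1 | intermediate
19 | 3,7,8-tris(benzyloxy)-2-[4-(benzyloxy)phenyl]-6-{(2S,4R)-7,8-bis(benzyloxy)-2-[4-(benzyloxy)phenyl]chroman-4-yl}-4H-chromen-4-one (upper unit 2,4-trans) | O(Cc9ccccc9)c1ccc([C@@H]2C[C@@H](c5cc4c(c(OCc9ccccc9)c5OCc9ccccc9)oc(-c8ccc(OCc9ccccc9)cc8)c(OCc9ccccc9)c4=O)c3ccc(OCc9ccccc9)c(OCc9ccccc9)c3O2)cc1 | intermediate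
20 | 3,7,8-tris(benzyloxy)-2-[4-(benzyloxy)phenyl]-6-{(2S,4R)-7,8-bis(benzyloxy)-2-[4-(benzyloxy)phenyl]chroman-4-yl}chroman-4-one, stereoisomer mixture at lower C2 and C3 | O(Cc9ccccc9)c1ccc([C@@H]2C[C@@H](c5cc4c(c(OCc9ccccc9)c5OCc9ccccc9)OC(c8ccc(OCc9ccccc9)cc8)C(OCc9ccccc9)C4=O)c3ccc(OCc9ccccc9)c(OCc9ccccc9)c3O2)cc1 | intermediate
21 | (2R,3R,4R)-3,7,8-tris(benzyloxy)-2-[4-(benzyloxy)phenyl]-6-{(2S,4R)-7,8-bis(benzyloxy)-2-[4-(benzyloxy)phenyl]chroman-4-yl}chroman-4-ol (lower unit all-cis) | O(Cc9ccccc9)c1ccc([C@@H]2C[C@@H](c5cc4c(c(OCc9ccccc9)c5OCc9ccccc9)O[C@H](c8ccc(OCc9ccccc9)cc8)[C@H](OCc9ccccc9)[C@@H]4O)c3ccc(OCc9ccccc9)c(OCc9ccccc9)c3O2)cc1 | intermediate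
22 | (2R,3R,4R)-6-[(2S,4S)-7,8-dihydroxy-2-(4-hydroxyphenyl)chroman-4-yl]-2-(4-hydroxyphenyl)chromane-3,4,7,8-tetrol, CNP0209379.1 | Oc1ccc([C@@H]2C[C@@H](c3cc4c(c(O)c3O)O[C@H](c3ccc(O)cc3)[C@H](O)[C@@H]4O)c3ccc(O)c(O)c3O2)cc1 | target

**Totals.** 16 steps in all. The longest linear sequence is 13 steps (steps 1, 2, 3, 4, 5, 7, 8, 11, 12, 13, 14, 15, 16, from 1 to 22).

**Steps most likely to fail**

1. Step 15. The dynamic resolution may stall as a plain kinetic resolution if C2 equilibrates too slowly through ring opening and re-closure, and diastereoselectivity may erode if the 2,3-trans ketones are reduced competitively. Fallback, from 20 back to 21: rely on substrate control instead of catalyst control. The ketone mixture 20, mainly 2,3-cis after the kinetic protonation of step 14, is reduced with NaBH4 in THF/MeOH at −40 °C. Hydride adds anti to the axial C3 benzyloxy group and the C2 aryl group, so both lower-unit series give all-cis alcohols: 21 and the lower-unit (2S,3S,4S) diastereomer of 21 F1. Because the upper unit is a single enantiomer these two are diastereomers; they are separated by preparative HPLC, and 21 rejoins the route at step 16.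

2. Step 14. Hydride may attack the carbonyl (1,2) or fail to transfer to the tetrasubstituted, alkoxy-donated C2=C3 bond. Fallback, from 19 directly to 21: asymmetric hydrogenation of the flavone with a chiral ruthenium bis(N-heterocyclic carbene) catalyst (Ru(cod)(2-methylallyl)2, chiral imidazolinium salt, KOt-Bu, H2 under pressure, toluene), a reaction known to turn flavones into cis-flavan-4-ols. Syn delivery of hydrogen to C2=C3 and reduction of the ketone from the same face would give the all-cis array in one step. This bypasses 20 and makes no new compound (F0).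

3. Step 11. Protodeboronation of the hindered ortho-alkoxy boronate may outrun transmetalation, and the enone is deactivated once its ortho-phenol is deprotonated. Fallback, from 14 back to 17: mask the phenol. Aldehyde 14 is allylated (allyl bromide, K2CO3, DMF) to 2-(allyloxy)-3,4-bis(benzyloxy)benzaldehyde F2. Claisen–Schmidt condensation of F2 with 15 gives the O-allyl chalcone F3. The same rhodium/(R)-BINAP addition of 12 to this neutral enone gives the O-allyl ketone F4. Pd(PPh3)4 and morpholine in THF then remove the allyl group and return 17.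

**Further compounds**

F1 | step 15 | (2S,3S,4S)-3,7,8-tris(benzyloxy)-2-[4-(benzyloxy)phenyl]-6-{(2S,4R)-7,8-bis(benzyloxy)-2-[4-(benzyloxy)phenyl]chroman-4-yl}chroman-4-ol | O(Cc9ccccc9)c1ccc([C@@H]2C[C@@H](c5cc4c(c(OCc9ccccc9)c5OCc9ccccc9)O[C@@H](c8ccc(OCc9ccccc9)cc8)[C@@H](OCc9ccccc9)[C@H]4O)c3ccc(OCc9ccccc9)c(OCc9ccccc9)c3O2)cc1
F0 | step 14 | none | none
F2 | step 11 | 2-(allyloxy)-3,4-bis(benzyloxy)benzaldehyde | O=Cc1ccc(OCc9ccccc9)c(OCc9ccccc9)c1OCC=C
F3 | step 11 | (E)-3-[2-(allyloxy)-3,4-bis(benzyloxy)phenyl]-1-[4-(benzyloxy)phenyl]prop-2-en-1-one | O=C(/C=C/c1ccc(OCc9ccccc9)c(OCc9ccccc9)c1OCC=C)c8ccc(OCc9ccccc9)cc8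
F4 | step 11 | (3R)-3-[2-(allyloxy)-3,4-bis(benzyloxy)phenyl]-1-[4-(benzyloxy)phenyl]-3-{3,7,8-tris(benzyloxy)-2-[4-(benzyloxy)phenyl]-4-oxo-4H-chromen-6-yl}propan-1-one | O(Cc9ccccc9)c1ccc(C(=O)C[C@@H](c5cc4c(c(OCc9ccccc9)c5OCc9ccccc9)oc(-c8ccc(OCc9ccccc9)cc8)c(OCc9ccccc9)c4=O)c3ccc(OCc9ccccc9)c(OCc9ccccc9)c3OCC=C)cc1
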